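## Structural features

The target is a cis-fused octalin in which ring A (C1–C2–C3–C4–C4a–C8a, decalin numbering) holds a C3=C4 double bond and ring B (C4a–C5–C6–C7–C8–C8a) is saturated. C1 carries a (2E,4E)-penta-2,4-dienoic acid chain, C2 an (E)-but-2-en-2-yl group, C3 and C8 one methyl each, and C7 a sulfate monoester. The six stereocentres C2, C1, C8a, C4a, C8 and C7 form one unbroken array. H2, H4a, H8a, H8 and H7 lie on one face, so the C8a–C1 bond, the C8 methyl and the C7 oxygen are mutually cis on ring B, while the C1 chain is trans to both of its neighbours (the C2 butenyl group and C8). The fragile parts are the alkyl hydrogen sulfate (acid-labile, very polar), the dienoic acid, the doubly allylic C2–H and three alkenes that exclude unselective hydrogenation. The real difficulty is the crowded array C2–C1–C8a–C8–C7 combined with a cis ring fusion and a ring-A alkene that must sit at C3–C4 only. The key step uses the fact that C4 is an sp2 carbon bonded to the fusion carbon C4a, whose hydrogen is cis to H8a: an alkenylpalladium at C4, held to C8a through C3–C2–C1, can reach the ring-B C4a=C5 alkene only on the tether face, so closing ring A at C4–C4a gives the cis fusion and leaves the ring-A alkene where the alkenyl iodide placed it.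

## Logic of the disconnections

38 ⇒ 36. The O–S bond at C7 and the O–ethyl bond of the ester are cut first. The hydrogen sulfate is the most labile and most polar group; it survives hydroxide but not acid, so it goes on in the last operation and the acid is unveiled right after it. The gain is that every earlier compound is neutral and can be chromatographed. The forward step must sulfate a secondary alcohol flanked by the C8 methyl and hydrolyse an ester without harming the sulfate or the diene.

36 ⇒ 35 ⇒ 33 + 34. After the silyl ether at C7 is restored, the double bond between the carbon on C1 and its neighbour is cut. One vinylogous olefination then brings four carbons and both E alkenes, and the sensitive dienoate is replaced by a plain aldehyde. The forward step must be E-selective and must not scramble C1; that is safe because 33 has its formyl group trans to both neighbours, the stable arrangement.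

33 ⇒ 32 ⇒ 31 ⇒ 30. These are redox adjustments: the aldehyde comes from the methyl ester through the alcohol, and the C5–C6 single bond comes from the cis-disubstituted alkene of 30. Nothing is simplified in the skeleton, but 30 is the direct product of the ring closure. The demand is a reduction that tells one disubstituted alkene from two trisubstituted ones.

30 ⇒ 29. The C4–C4a bond is cut, which opens ring A. Cutting here turns a bicycle with six stereocentres into a monocyclic cyclohexene whose ring-A alkene is already fixed, with its methyl and geometry, as a (Z)-alkenyl iodide. The forward step must form C4a with H4a cis to H8a and must place the new ring-B alkene at C5–C6.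

29 ⇒ 25. The C1–C2 bond is cut as a [3,3] shift. This takes apart the two adjacent stereocentres C1 and C2 and the (E)-butenyl alkene in one move: all three derive from one carbinol centre and one enolate geometry. The forward step needs the Z(O)-enolate and a chair transition state; because the allyl part is acyclic, that is the normal course.

25 ⇒ 24 + 9. The ester C–O bond is cut. This makes the route convergent: a ring-B acid and an iodo-dienol of similar size. The demand is only a mild esterification of an acid-sensitive dienyl carbinol.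

24 ⇒ 21 ⇒ 20. The C1–C8a bond is cut as a second [3,3] shift of an O-acetyl group. The crowded C8a centre, cis to the C8 methyl, is then made with an unsubstituted two-carbon ketene acetal, the least demanding partner, and the shift also moves the ring alkene to C4a=C5 where the key step needs it. The forward step needs the C5 oxygen on the same face as the C8 methyl; 21 has it, and it comes from 20 by inversion.

20 ⇒ 18 ⇒ 17 ⇒ 15. The C5–O bond and the C4a=C8a alkene are traced back to an epoxy ketone and then to an enone, i.e. a 1,3-transposition of oxygen from C8a to C5. This connects the allylic alcohol with a simple 2-methyl-3-silyloxycyclohexanone. The demands are a face-selective epoxidation and a β-silyloxy ketone that survives base.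

15 ⇒ 14 ⇒ 12 ⇒ 11 ⇒ 10. The C8a oxygen and H8 are removed as a hydroboration, which sets the C8 methyl cis to the C7 silyl ether because borane attacks anti to that ether. The C7 centre itself comes from an enantioselective ketone reduction of 10, so the absolute configuration of ring B rests on one catalytic step.

9 ⇒ 8 ⇒ 4 + 7, 4 ⇒ 3 ⇒ 1, 7 ⇒ 5. The carbinol centre comes from an enantioselective reduction of the methyl ketone, the C=C bond next to it from a Wittig reaction, and the (Z)-iodoalkene from anti-carbometalation of 1. The demands are retention of the (Z)-iodoalkene through oxidation and olefination, and E-selectivity in the Wittig step.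

## Other disconnections considered

Alternative 1: The cut is the C4a–C5 bond, made while a C3–C7 bond is broken that exists only in a bridged precursor, the bicyclo[2.2.2]octenol A1. There ring A is already present, C3 is a methyl-bearing bridgehead and C7 carries hydroxyl and vinyl groups. The forward step is deprotonation with KH and 18-crown-6, an anionic oxy-Cope shift and protonation of the C7 enolate to give A2.
- In favour: the step is pericyclic and stereospecific, needs no transition metal, and delivers ring B together with the C7 oxygen, which is better than the chosen plan in what one step builds.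
- Equal: the cis fusion is imposed by the bicycle, as the tether imposes it in the chosen plan, and the C3=C4 alkene is released at a fixed position.
- Against: A1 has six stereocentres, among them a quaternary bridgehead, and the vinyl group must stand syn to the alkene bridge. Building it (a cycloaddition to a methyl-substituted cyclohexadiene, then face-selective vinyl addition next to the C8 methyl) is linear, and each selectivity is open. In A2, C8 is α to the ketone and can epimerise, and the ketone must still be reduced cis to the C8 methyl.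
- Comparison: mechanistically cleaner, structurally less convergent, and not shorter, because the C1 side chain still has to be built as in the chosen plan.

Alternative 2: The cut is the C1–C8a bond. The precursor A3 is a ring-B enone (C7 ketone, C8=C8a) with a (Z)-alkenyl chain at C4a that ends in an aldehyde. Pyrrolidine and benzoic acid form the enamine, whose C1 adds to C8a in a 6-exo Michael closure to give A4.
- In favour: the conditions are mild and metal-free. C1 arrives at the aldehyde oxidation level, which saves the ester-to-aldehyde adjustment and is better than the chosen plan on that point. C1 and C8 are epimerisable, so thermodynamic control is available.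
- Equal: the ring-A alkene position is fixed beforehand by the chain, as in the chosen plan.
- Against: the ring fusion is not enforced. A six-membered ring can close cis or trans onto the enone, so the cis fusion rests on kinetic face selectivity, which is weaker than the syn insertion of the chosen plan. C8 is set by protonation, and it is not clear that equilibration favours the methyl cis to the C8a–C1 bond. The C7 ketone must be reduced in the presence of the aldehyde. A3 needs a (Z)-trisubstituted alkene between two stereocentres, one of them γ to an enone.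
- Comparison: step count similar, stereochemical certainty lower.

Alternative 3: The cuts are C4a–C5 and C8–C8a. The ring-A enone A5 (C4 ketone, C4a=C8a) and the diene A6 combine under Me2AlCl in an endo [4+2] reaction to give A7.
- In favour: it is convergent and forms two bonds and three stereocentres (C4a, C8a, C8) in one step, more than the chosen key step does. The C8 methyl is set in the same event, which is better than the chosen plan.
- Equal: the cis fusion follows from suprafacial addition.
- Against: A5 is a cyclohexenone with three contiguous stereocentres, one of which (C3) is destroyed later. Its β-carbon C8a is flanked by the branched C1, so reactivity is low and the face selectivity depends on the C1 substituent. Afterwards the C4 ketone must be turned into the C3=C4 alkene, with enolisation toward C3 and not toward C4a, and the C6=C7 enol ether into the C7 alcohol cis to the methyl.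
- Comparison: these adjustments cost at least four steps and carry a regiochemical risk that the chosen plan does not have, since there the alkene position is inherent in the alkenyl iodide. The count is not lower overall.

Key step: step 17

Remarks on the chemistry (assumptions):
- TBSO stands for tert-butyldimethylsilyloxy. Decalin numbering (C1–C8a) is used for ring positions throughout.
- The target is taken as the doubly protonated form. Step 23 therefore ends with an acidification; in practice the compound would be stored as a salt.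
- 29 and 30 carry C1 in the configuration of 38, because C1 is created in the acyclic shift of step 16. No C1 equilibration is scheduled; it is kept as a fallback.
- 2-Methylcyclohex-2-en-1-one (10) and the phosphonate 34 are taken as purchased materials.

## Steps

Step 1
Reactants: 1 prop-2-yn-1-ol
Product: 3 (2Z)-3-iodo-2-methylprop-2-en-1-ol, via alkenylmagnesium alkoxide 2 (not isolated)
Conditions: MeMgBr (2.5 equiv), CuI (10 mol %), THF, −10 °C → rt; then I2, THF, −78 → 0 °C
Reagents that add atoms: methylmagnesium bromide, C[Mg]Br; iodine, II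
Why: Copper-catalysed anti-carbomagnesiation of the propargylic alkoxide puts methyl on C2 and magnesium on C3 cis to the CH2O group (chelate 2); iodinolysis with retention should give the (Z)-iodoalkene that becomes C3(Me)=C4–I.

Step 2
Reactants: 3 (2Z)-3-iodo-2-methylprop-2-en-1-ol
Product: 4 (2Z)-3-iodo-2-methylprop-2-enal
Conditions: MnO2 (activated, excess), CH2Cl2, rt, dark; used without storage
Reagents that add atoms: none
Why: Allylic alcohol oxidation on MnO2 is neutral and should leave the alkenyl iodide and its (Z) geometry intact; the aldehyde is used at once because it isomerises on standing.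

Step 3
Reactants: 5 3-bromobutan-2-one
Product: 7 3-(triphenyl-λ5-phosphanylidene)butan-2-one, via phosphonium bromide 6 (not isolated)
Conditions: PPh3, PhMe, 90 °C; then NaOH (2 M aq), CH2Cl2, rt
Reagents that add atoms: triphenylphosphine, c1ccc(cc1)P(c1ccccc1)c1ccccc1
Why: SN2 displacement of the α-bromo ketone by the phosphine and deprotonation of the salt give the ketone-stabilised ylide (Wittig reagent preparation).

Step 4
Reactants: 4 (2Z)-3-iodo-2-methylprop-2-enal; 7 3-(triphenyl-λ5-phosphanylidene)butan-2-one
Product: 8 (3E,5Z)-6-iodo-3,5-dimethylhexa-3,5-dien-2-one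
Conditions: CH2Cl2, 40 °C, dark
Reagents that add atoms: none
Why: Wittig olefination with a stabilised, α-branched ylide should give the (E)-trisubstituted enone (acetyl trans to the iodoalkenyl group), while the (Z)-iodoalkene is a spectator.

Step 5
Reactants: 8 (3E,5Z)-6-iodo-3,5-dimethylhexa-3,5-dien-2-one
Product: 9 (2S,3E,5Z)-6-iodo-3,5-dimethylhexa-3,5-dien-2-ol
Conditions: (R)-Me-CBS oxazaborolidine [(R)-1-methyl-3,3-diphenyltetrahydro-1H,3H-pyrrolo[1,2-c][1,3,2]oxazaborole] (20 mol %), BH3·SMe2, THF, −30 °C; MeOH quench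
Reagents that add atoms: none
Why: Corey–Bakshi–Shibata reduction: the α-methyl alkenyl group acts as the large and the methyl as the small substituent, so the (R)-catalyst should deliver hydride to give the (S)-carbinol, the centre that later encodes C2 and C1.

Step 6
Reactants: 10 2-methylcyclohex-2-en-1-one
Product: 11 (1R)-2-methylcyclohex-2-en-1-ol
Conditions: (S)-Me-CBS oxazaborolidine [(S)-1-methyl-3,3-diphenyltetrahydro-1H,3H-pyrrolo[1,2-c][1,3,2]oxazaborole] (10 mol %), BH3·SMe2, THF, −20 °C; MeOH quench
Reagents that add atoms: none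
Why: Corey–Bakshi–Shibata 1,2-reduction of an α-substituted cyclic enone (alkenyl side large, CH2 side small) should give the (R)-allylic alcohol; this carbon becomes C7.

Step 7
Reactants: 11 (1R)-2-methylcyclohex-2-en-1-ol
Product: 12 tert-butyldimethyl{[(1R)-2-methylcyclohex-2-en-1-yl]oxy}silane
Conditions: TBSCl, imidazole, DMF, rt
Reagents that add atoms: tert-butyldimethylsilyl chloride, CC(C)(C)[Si](C)(C)Cl
Why: Standard silylation; the bulky ether protects C7–O to the end and serves as the face-directing group of the next step.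

Step 8
Reactants: 12 tert-butyldimethyl{[(1R)-2-methylcyclohex-2-en-1-yl]oxy}silane
Product: 14 (1R,2S,3R)-3-TBSO-2-methylcyclohexan-1-ol, via alkylborane 13 (not isolated)
Conditions: BH3·THF, THF, 0 °C → rt; then NaOH (3 M aq), H2O2 (30%), 0 °C → rt
Reagents that add atoms: hydrogen peroxide, OO
Why: Hydroboration–oxidation: borane should add anti to the allylic silyl ether with boron on the less substituted carbon, so hydrogen enters C8 trans to the oxygen and the C8 methyl ends cis to the C7 silyl ether; oxidation proceeds with retention.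

Step 9
Reactants: 14 (1R,2S,3R)-3-TBSO-2-methylcyclohexan-1-ol
Product: 15 (2R,3R)-3-TBSO-2-methylcyclohexan-1-one
Conditions: Dess–Martin periodinane, pyridine, CH2Cl2, 0 °C → rt
Reagents that add atoms: none
Why: Buffered Dess–Martin oxidation is non-basic and non-acidic, so the α-methyl centre cis to the silyl ether should not epimerise and the β-silyloxy group should not eliminate.

Step 10
Reactants: 15 (2R,3R)-3-TBSO-2-methylcyclohexan-1-one
Product: 17 (5R,6R)-5-TBSO-6-methylcyclohex-2-en-1-one, via silyl enol ether 16 (not isolated)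
Conditions: LiN(i-Pr)2, THF, −78 °C; TMSCl; then Pd(OAc)2 (1.05 equiv), MeCN, rt
Reagents that add atoms: none
Why: Saegusa–Ito dehydrogenation: kinetic deprotonation takes the unhindered CH2 side (not the tertiary α-carbon next to the silyl ether), and divalent palladium converts the silyl enol ether into the enone and is reduced to zerovalent palladium.

Step 11
Reactants: 17 (5R,6R)-5-TBSO-6-methylcyclohex-2-en-1-one
Product: 18 (1R,3R,4R,6R)-4-TBSO-3-methyl-7-oxabicyclo[4.1.0]heptan-2-one
Conditions: H2O2 (30%), NaOH (0.2 equiv, aq), MeOH, −15 → 0 °C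
Reagents that add atoms: hydrogen peroxide, OO
Why: Nucleophilic (Weitz–Scheffer) epoxidation: hydroperoxide should attack the β-carbon on the face opposite to the cis methyl and silyloxy groups, which places the oxirane trans to both.

Step 12
Reactants: 18 (1R,3R,4R,6R)-4-TBSO-3-methyl-7-oxabicyclo[4.1.0]heptan-2-one
Product: 20 (1R,4S,5R)-5-TBSO-4-methylcyclohex-2-en-1-ol, via epoxy hydrazone 19 (not isolated)
Conditions: N2H4·H2O, AcOH (cat.), MeOH, 0 °C → rt
Reagents that add atoms: none
Why: Wharton transposition: the hydrazone opens the oxirane to an alkenyl diazene that loses N2, which gives the C4a=C8a alkene and leaves the C5–O bond with its configuration, trans to the methyl and silyloxy groups.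

Step 13
Reactants: 20 (1R,4S,5R)-5-TBSO-4-methylcyclohex-2-en-1-ol
Product: 21 (1S,4S,5R)-5-TBSO-4-methylcyclohex-2-en-1-yl acetate
Conditions: AcOH, PPh3, DIAD, PhMe, 0 °C → rt
Reagents that add atoms: acetic acid, CC(=O)O
Why: Mitsunobu esterification: SN2 displacement of the oxyphosphonium group by acetate inverts C5, so the ester oxygen ends cis to the C8 methyl and the C7 silyl ether (all-cis).

Step 14
Reactants: 21 (1S,4S,5R)-5-TBSO-4-methylcyclohex-2-en-1-yl acetate
Product: 24 2-[(1S,5R,6S)-5-TBSO-6-methylcyclohex-2-en-1-yl]acetic acid, via ketene acetal 22 (not isolated), via silyl ester 23 (not isolated)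
Conditions: TMSCl, Et3N, LiN(i-Pr)2, THF, −78 °C → rt → 60 °C; then citric acid (1 M aq)
Reagents that add atoms: none
Why: Ireland–Claisen rearrangement of an acetate: the suprafacial [3,3] shift forms C1–C8a on the face that carried the C5 oxygen, cis to the C8 methyl, and moves the alkene to C4a=C5; the unsubstituted ketene acetal is the least hindered partner for this crowded carbon and creates no stereocentre at C1.

Step 15
Reactants: 24 2-[(1S,5R,6S)-5-TBSO-6-methylcyclohex-2-en-1-yl]acetic acid; 9 (2S,3E,5Z)-6-iodo-3,5-dimethylhexa-3,5-dien-2-ol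
Product: 25 (2S,3E,5Z)-6-iodo-3,5-dimethylhexa-3,5-dien-2-yl 2-[(1S,5R,6S)-5-TBSO-6-methylcyclohex-2-en-1-yl]acetate
Conditions: DCC, 4-(dimethylamino)pyridine (10 mol %), CH2Cl2, 0 °C → rt
Reagents that add atoms: none
Why: Steglich esterification is neutral to basic and should not ionise the dienyl carbinol, whose configuration is retained; the minor enantiomer of either partner gives a diastereomer that can be removed here.

Step 16
Reactants: 25 (2S,3E,5Z)-6-iodo-3,5-dimethylhexa-3,5-dien-2-yl 2-[(1S,5R,6S)-5-TBSO-6-methylcyclohex-2-en-1-yl]acetate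
Product: 29 methyl (2S,3S,4E)-2-[(1S,5R,6S)-5-TBSO-6-methylcyclohex-2-en-1-yl]-3-[(1Z)-1-iodoprop-1-en-2-yl]-4-methylhex-4-enoate, via ketene acetal 26 (not isolated), via silyl ester 27 (not isolated), via carboxylic acid 28 (not isolated)
Conditions: LiN(i-Pr)2, THF/DMPU (4:1), −78 °C; TMSCl; −78 → 50 °C; citric acid (1 M aq); then TMSCHN2, PhMe/MeOH (4:1), 0 °C
Reagents that add atoms: (trimethylsilyl)diazomethane, C[Si](C)(C)C=[N+]=[N-]
Why: Ireland–Claisen rearrangement: in THF/DMPU the Z(O)-enolate should form and give the (Z)-ketene acetal 26 (C8a cis to OSiMe3); the acyclic chair with the carbinol methyl equatorial forms C1–C2, transfers the (S) centre to C2, gives the (E)-butenyl alkene and, with C8a equatorial, the C1 configuration shown; methylation of acid 28 then gives the ester.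

Step 17
Reactants: 29 methyl (2S,3S,4E)-2-[(1S,5R,6S)-5-TBSO-6-methylcyclohex-2-en-1-yl]-3-[(1Z)-1-iodoprop-1-en-2-yl]-4-methylhex-4-enoate
Product: 30 methyl (1S,2S,4aS,7R,8S,8aS)-2-[(2E)-but-2-en-2-yl]-7-TBSO-3,8-dimethyl-1,2,4a,7,8,8a-hexahydronaphthalene-1-carboxylate
Conditions: Pd(OAc)2 (10 mol %), PPh3 (25 mol %), Ag2CO3 (2 equiv), MeCN, 80 °C
Reagents that add atoms: none
Why: Intramolecular Heck reaction: PPh3 reduces Pd(OAc)2 to zerovalent palladium, which inserts into the C4–I bond with retention of the (Z) geometry, and Ag2CO3 removes iodide so that the cationic alkenylpalladium binds the ring-B alkene. Syn carbopalladation of C4a=C5 forms the C4–C4a bond and closes ring A in the 6-exo-trig mode; the 7-endo mode would give a bridged ring, and the butenyl alkene could be reached only by 4-exo or 5-endo closure. The new stereocentre C4a is set by the substrate: the chain C3–C2–C1 hangs from C8a on the face cis to the C8 methyl and can deliver C4 only to that face, which puts H4a cis to H8a. Palladium is left on C5 syn to the new bond; H4a is anti to it, so the only syn β-hydrogen is on C6 and elimination gives the C5=C6 alkene without touching C4a. Migration toward C7 is blocked because H7 is anti to the palladium face, and the silver salt suppresses re-addition of palladium hydride. The ring-A alkene needs no regiocontrol, because C3=C4 with its methyl is the former alkenyl iodide, whose (Z) geometry places C2 and C4a cis as the ring requires. The closest known reaction type is the intramolecular Heck cyclisation of alkenyl iodides onto cycloalkenes to give cis-fused bicycles.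

Step 18
Reactants: 30 methyl (1S,2S,4aS,7R,8S,8aS)-2-[(2E)-but-2-en-2-yl]-7-TBSO-3,8-dimethyl-1,2,4a,7,8,8a-hexahydronaphthalene-1-carboxylate
Product: 31 methyl (1S,2S,4aS,7R,8S,8aS)-2-[(2E)-but-2-en-2-yl]-7-TBSO-3,8-dimethyl-1,2,4a,5,6,7,8,8a-octahydronaphthalene-1-carboxylate
Conditions: 2-nitrobenzenesulfonohydrazide, Et3N, CH2Cl2, rt
Reagents that add atoms: none
Why: Diimide reduction: concerted syn transfer of H2 is much faster for the cis-disubstituted C5=C6 alkene than for the two trisubstituted alkenes, and it leaves the ester and the silyl ether alone.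

Step 19
Reactants: 31 methyl (1S,2S,4aS,7R,8S,8aS)-2-[(2E)-but-2-en-2-yl]-7-TBSO-3,8-dimethyl-1,2,4a,5,6,7,8,8a-octahydronaphthalene-1-carboxylate
Product: 32 [(1S,2S,4aS,7R,8S,8aR)-2-[(2E)-but-2-en-2-yl]-7-TBSO-3,8-dimethyl-1,2,4a,5,6,7,8,8a-octahydronaphthalen-1-yl]methanol
Conditions: i-Bu2AlH (3 equiv), CH2Cl2, −78 → 0 °C; KNaC4H4O6 (aq)
Reagents that add atoms: none
Why: Full reduction of the hindered ester to the primary alcohol avoids the over- or under-reduction of a one-step ester-to-aldehyde reduction; alkenes and the silyl ether are inert.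

Step 20
Reactants: 32 [(1S,2S,4aS,7R,8S,8aR)-2-[(2E)-but-2-en-2-yl]-7-TBSO-3,8-dimethyl-1,2,4a,5,6,7,8,8a-octahydronaphthalen-1-yl]methanol
Product: 33 (1S,2S,4aS,7R,8S,8aS)-2-[(2E)-but-2-en-2-yl]-7-TBSO-3,8-dimethyl-1,2,4a,5,6,7,8,8a-octahydronaphthalene-1-carbaldehyde
Conditions: Dess–Martin periodinane, pyridine, CH2Cl2, 0 °C → rt
Reagents that add atoms: none
Why: Buffered Dess–Martin oxidation stops at the aldehyde; C1 keeps its configuration, which is in any case the stable one (formyl trans to the butenyl group and to C8).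

Step 21
Reactants: 33 (1S,2S,4aS,7R,8S,8aS)-2-[(2E)-but-2-en-2-yl]-7-TBSO-3,8-dimethyl-1,2,4a,5,6,7,8,8a-octahydronaphthalene-1-carbaldehyde; 34 ethyl (2E)-4-(diethoxyphosphoryl)but-2-enoate
Product: 35 ethyl (2E,4E)-5-[(1S,2S,4aS,7R,8S,8aR)-2-[(2E)-but-2-en-2-yl]-7-TBSO-3,8-dimethyl-1,2,4a,5,6,7,8,8a-octahydronaphthalen-1-yl]penta-2,4-dienoate
Conditions: LiN(SiMe3)2, THF, −78 °C → rt
Reagents that add atoms: none
Why: Vinylogous Horner–Wadsworth–Emmons olefination: the phosphonate anion reacts at the carbon next to phosphorus and the stabilised reagent should give the new alkene (E), while the (2E) alkene comes with the reagent.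

Step 22
Reactants: 35 ethyl (2E,4E)-5-[(1S,2S,4aS,7R,8S,8aR)-2-[(2E)-but-2-en-2-yl]-7-TBSO-3,8-dimethyl-1,2,4a,5,6,7,8,8a-octahydronaphthalen-1-yl]penta-2,4-dienoate
Product: 36 ethyl (2E,4E)-5-[(1S,2S,4aS,7R,8S,8aR)-2-[(2E)-but-2-en-2-yl]-7-hydroxy-3,8-dimethyl-1,2,4a,5,6,7,8,8a-octahydronaphthalen-1-yl]penta-2,4-dienoate
Conditions: HF·pyridine, pyridine, THF, 0 °C → rt
Reagents that add atoms: none
Why: Fluoride-driven cleavage of the secondary silyl ether under buffered conditions should spare the dienoate and the trisubstituted alkenes.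

Step 23
Reactants: 36 ethyl (2E,4E)-5-[(1S,2S,4aS,7R,8S,8aR)-2-[(2E)-but-2-en-2-yl]-7-hydroxy-3,8-dimethyl-1,2,4a,5,6,7,8,8a-octahydronaphthalen-1-yl]penta-2,4-dienoate
Product: 38 (2E,4E)-5-[(1S,2S,4aS,7R,8S,8aR)-2-[(2E)-but-2-en-2-yl]-3,8-dimethyl-7-(sulfooxy)-1,2,4a,5,6,7,8,8a-octahydronaphthalen-1-yl]penta-2,4-dienoic acid, via pyridinium sulfate 37 (not isolated)
Conditions: SO3·pyridine (5 equiv), pyridine, 40 °C; then LiOH, THF/MeOH/H2O, rt; then HCl (1 M aq), 0 °C, reversed-phase desalting
Reagents that add atoms: sulfur trioxide–pyridine complex, O=S(=O)([O-])[n+]1ccccc1; lithium hydroxide, [Li+].[OH-]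
Why: O-Sulfation of the alcohol with retention at C7, then saponification in the same flask: a sulfate monoester anion resists hydroxide, so only the ethyl ester is hydrolysed, and cold acidification gives the acid form.

## Compound list

1 | prop-2-yn-1-ol | C#CCO | starting material
2 | cyclic alkenylmagnesium alkoxide (4-methyl-2,5-dihydro-1,2-oxamagnesole) | CC1=C[Mg]OC1 | intermediate
3 | (2Z)-3-iodo-2-methylprop-2-en-1-ol | OC/C(C)=C\I | intermediate
4 | (2Z)-3-iodo-2-methylprop-2-enal | O=C/C(C)=C\I | intermediate
5 | 3-bromobutan-2-one | CC(Br)C(C)=O | starting material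
6 | (3-oxobutan-2-yl)triphenylphosphonium bromide | CC(=O)C(C)[P+](c1ccccc1)(c1ccccc1)c1ccccc1.[Br-] | intermediate
7 | 3-(triphenyl-λ5-phosphanylidene)butan-2-one | CC(=O)C(C)=P(c1ccccc1)(c1ccccc1)c1ccccc1 | intermediate
8 | (3E,5Z)-6-iodo-3,5-dimethylhexa-3,5-dien-2-one | CC(=O)/C(C)=C/C(C)=C\I | intermediate
9 | (2S,3E,5Z)-6-iodo-3,5-dimethylhexa-3,5-dien-2-ol | C[C@H](O)/C(C)=C/C(C)=C\I | intermediate
10 | 2-methylcyclohex-2-en-1-one | CC1=CCCCC1=O | starting material
11 | (1R)-2-methylcyclohex-2-en-1-ol | CC1=CCCC[C@H]1O | intermediate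
12 | tert-butyldimethyl{[(1R)-2-methylcyclohex-2-en-1-yl]oxy}silane | CC1=CCCC[C@H]1O[Si](C)(C)C(C)(C)C | intermediate
13 | [(1R,2S,3R)-3-TBSO-2-methylcyclohexyl]borane | C[C@H]1[C@H]([BH2])CCC[C@H]1O[Si](C)(C)C(C)(C)C | intermediate
14 | (1R,2S,3R)-3-TBSO-2-methylcyclohexan-1-ol | C[C@H]1[C@H](O)CCC[C@H]1O[Si](C)(C)C(C)(C)C | intermediate
15 | (2R,3R)-3-TBSO-2-methylcyclohexan-1-one | C[C@H]1C(=O)CCC[C@H]1O[Si](C)(C)C(C)(C)C | intermediate
16 | tert-butyldimethyl{[(1R,2R)-2-methyl-3-(trimethylsilyloxy)cyclohex-3-en-1-yl]oxy}silane (kinetic silyl enol ether of 15) | C[C@H]1C(O[Si](C)(C)C)=CCC[C@H]1O[Si](C)(C)C(C)(C)C | intermediate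
17 | (5R,6R)-5-TBSO-6-methylcyclohex-2-en-1-one | C[C@H]1C(=O)C=CC[C@H]1O[Si](C)(C)C(C)(C)C | intermediate
18 | (1R,3R,4R,6R)-4-TBSO-3-methyl-7-oxabicyclo[4.1.0]heptan-2-one (oxirane trans to methyl and TBSO) | C[C@H]1C(=O)[C@@H]2O[C@@H]2C[C@H]1O[Si](C)(C)C(C)(C)C | intermediate
19 | hydrazone of 18 at the ketone carbon (the four stereocentres unchanged) | C[C@H]1C(=NN)[C@@H]2O[C@@H]2C[C@H]1O[Si](C)(C)C(C)(C)C | intermediate
20 | (1R,4S,5R)-5-TBSO-4-methylcyclohex-2-en-1-ol (hydroxyl trans to methyl and TBSO) | O[C@H]1C=C[C@H](C)[C@H](O[Si](C)(C)C(C)(C)C)C1 | intermediate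
21 | (1S,4S,5R)-5-TBSO-4-methylcyclohex-2-en-1-yl acetate (all-cis) | CC(=O)O[C@@H]1C=C[C@H](C)[C@H](O[Si](C)(C)C(C)(C)C)C1 | intermediate
22 | O-trimethylsilyl ketene acetal of 21 | C=C(O[Si](C)(C)C)O[C@@H]1C=C[C@H](C)[C@H](O[Si](C)(C)C(C)(C)C)C1 | intermediate
23 | trimethylsilyl ester of 24 | C[Si](C)(C)OC(=O)C[C@H]1C=CC[C@@H](O[Si](C)(C)C(C)(C)C)[C@H]1C | intermediate
24 | 2-[(1S,5R,6S)-5-TBSO-6-methylcyclohex-2-en-1-yl]acetic acid | OC(=O)C[C@H]1C=CC[C@@H](O[Si](C)(C)C(C)(C)C)[C@H]1C | intermediate
25 | (2S,3E,5Z)-6-iodo-3,5-dimethylhexa-3,5-dien-2-yl 2-[(1S,5R,6S)-5-TBSO-6-methylcyclohex-2-en-1-yl]acetate | C[C@H](OC(=O)C[C@H]1C=CC[C@@H](O[Si](C)(C)C(C)(C)C)[C@H]1C)/C(C)=C/C(C)=C\I | intermediate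
26 | (Z)-O-trimethylsilyl ketene acetal of 25 (ring carbon cis to OSiMe3) | C[Si](C)(C)O/C(O[C@@H](C)/C(C)=C/C(C)=C\I)=C\[C@H]1C=CC[C@@H](O[Si](C)(C)C(C)(C)C)[C@H]1C | intermediate
27 | trimethylsilyl ester of 28 | C/C=C(\C)[C@@H](/C(C)=C\I)[C@@H](C(=O)O[Si](C)(C)C)[C@H]1C=CC[C@@H](O[Si](C)(C)C(C)(C)C)[C@H]1C | intermediate
28 | (2S,3S,4E)-2-[(1S,5R,6S)-5-TBSO-6-methylcyclohex-2-en-1-yl]-3-[(1Z)-1-iodoprop-1-en-2-yl]-4-methylhex-4-enoic acid | C/C=C(\C)[C@@H](/C(C)=C\I)[C@@H](C(=O)O)[C@H]1C=CC[C@@H](O[Si](C)(C)C(C)(C)C)[C@H]1C | intermediate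
29 | methyl (2S,3S,4E)-2-[(1S,5R,6S)-5-TBSO-6-methylcyclohex-2-en-1-yl]-3-[(1Z)-1-iodoprop-1-en-2-yl]-4-methylhex-4-enoate | C/C=C(\C)[C@@H](/C(C)=C\I)[C@@H](C(=O)OC)[C@H]1C=CC[C@@H](O[Si](C)(C)C(C)(C)C)[C@H]1C | intermediate
30 | methyl (1S,2S,4aS,7R,8S,8aS)-2-[(2E)-but-2-en-2-yl]-7-TBSO-3,8-dimethyl-1,2,4a,7,8,8a-hexahydronaphthalene-1-carboxylate | C/C=C(\C)[C@H]1C(C)=C[C@H]2C=C[C@@H](O[Si](C)(C)C(C)(C)C)[C@@H](C)[C@H]2[C@@H]1C(=O)OC | intermediate
31 | methyl (1S,2S,4aS,7R,8S,8aS)-2-[(2E)-but-2-en-2-yl]-7-TBSO-3,8-dimethyl-1,2,4a,5,6,7,8,8a-octahydronaphthalene-1-carboxylate | C/C=C(\C)[C@H]1C(C)=C[C@H]2CC[C@@H](O[Si](C)(C)C(C)(C)C)[C@@H](C)[C@H]2[C@@H]1C(=O)OC | intermediate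
32 | [(1S,2S,4aS,7R,8S,8aR)-2-[(2E)-but-2-en-2-yl]-7-TBSO-3,8-dimethyl-1,2,4a,5,6,7,8,8a-octahydronaphthalen-1-yl]methanol | C/C=C(\C)[C@H]1C(C)=C[C@H]2CC[C@@H](O[Si](C)(C)C(C)(C)C)[C@@H](C)[C@H]2[C@@H]1CO | intermediate
33 | (1S,2S,4aS,7R,8S,8aS)-2-[(2E)-but-2-en-2-yl]-7-TBSO-3,8-dimethyl-1,2,4a,5,6,7,8,8a-octahydronaphthalene-1-carbaldehyde | C/C=C(\C)[C@H]1C(C)=C[C@H]2CC[C@@H](O[Si](C)(C)C(C)(C)C)[C@@H](C)[C@H]2[C@@H]1C=O | intermediate
34 | ethyl (2E)-4-(diethoxyphosphoryl)but-2-enoate | CCOC(=O)/C=C/CP(=O)(OCC)OCC | starting material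
35 | ethyl (2E,4E)-5-[(1S,2S,4aS,7R,8S,8aR)-2-[(2E)-but-2-en-2-yl]-7-TBSO-3,8-dimethyl-1,2,4a,5,6,7,8,8a-octahydronaphthalen-1-yl]penta-2,4-dienoate | C/C=C(\C)[C@H]1C(C)=C[C@H]2CC[C@@H](O[Si](C)(C)C(C)(C)C)[C@@H](C)[C@H]2[C@@H]1/C=C/C=C/C(=O)OCC | intermediate
36 | ethyl (2E,4E)-5-[(1S,2S,4aS,7R,8S,8aR)-2-[(2E)-but-2-en-2-yl]-7-hydroxy-3,8-dimethyl-1,2,4a,5,6,7,8,8a-octahydronaphthalen-1-yl]penta-2,4-dienoate | C/C=C(\C)[C@H]1C(C)=C[C@H]2CC[C@@H](O)[C@@H](C)[C@H]2[C@@H]1/C=C/C=C/C(=O)OCC | intermediate
37 | pyridinium salt of the C7 sulfate monoester of 36 | C/C=C(\C)[C@H]1C(C)=C[C@H]2CC[C@@H](OS(=O)(=O)[O-])[C@@H](C)[C@H]2[C@@H]1/C=C/C=C/C(=O)OCC.c1cc[nH+]cc1 | intermediate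
38 | (2E,4E)-5-[(1S,2S,4aS,7R,8S,8aR)-2-[(2E)-but-2-en-2-yl]-3,8-dimethyl-7-(sulfooxy)-1,2,4a,5,6,7,8,8a-octahydronaphthalen-1-yl]penta-2,4-dienoic acid | C/C=C(\C)[C@H]1C(C)=C[C@H]2CC[C@@H](OS(=O)(=O)O)[C@@H](C)[C@H]2[C@@H]1/C=C/C=C/C(=O)O | target

## Step count and least certain steps

Total step count: 23. Longest linear sequence: 18 steps (steps 6–23, from 10). The dienol branch (steps 1–5) joins at step 15.

Step 17 (key step). What may go wrong: slow insertion at the crowded C4a, so that protodeiodination or decay of the alkenylpalladium competes, and migration of the new C5=C6 double bond by re-addition of palladium hydride. Fallback: starting from 29, ring A would be closed at the same C4–C4a bond by a 6-exo cyclisation of the C4 alkenyl radical (Bu3SnH, AIBN, PhH, 80 °C, slow addition). The C5 radical is reduced in the same operation, so this path gives 31 directly and rejoins the route at 31 (no new compound, F0). Its own weak point, hydrogen transfer from C8a to the alkenyl radical, is why it is not the first choice.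

Step 16. What may go wrong: incomplete Z(O)-selectivity in the enolisation, or leakage through a boat-like arrangement, which would erode the configuration at C1 (C2 and the butenyl geometry depend only on the carbinol centre). Fallback: control C1 thermodynamically instead. Starting from 25, the shift run in THF alone should give mainly the C1 epimer, methyl (2R,3S,4E)-2-[(1S,5R,6S)-5-TBSO-6-methylcyclohex-2-en-1-yl]-3-[(1Z)-1-iodoprop-1-en-2-yl]-4-methylhex-4-enoate F1. F1 would be taken through the conditions of steps 17–20 to the C1-epimeric Heck product F2, the C1-epimeric octahydro ester F3, the C1-epimeric alcohol F4 and the C1-epimeric aldehyde F5. In F5 the formyl group is cis to both neighbours; base (DBU, CH2Cl2, rt) would equilibrate it to 33, where the formyl group is trans to the butenyl group and to C8, and the route continues from 33.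

Step 11. What may go wrong: β-elimination of the silyloxy group from the enolate and epimerisation of the α-methyl centre under alkaline peroxide, or incomplete face selectivity. Fallback: build the oxirane without base. Starting from 17, reduction with NaBH4 and CeCl3·7H2O (hydride anti to the methyl and silyloxy groups) would give (1S,5R,6S)-5-TBSO-6-methylcyclohex-2-en-1-ol F6. Hydroxyl-directed epoxidation (VO(acac)2, t-BuOOH) would give the syn epoxy alcohol F7, and Dess–Martin oxidation the epoxy ketone F8, the diastereomer of 18 with the oxirane cis to the methyl group. Wharton transposition (N2H4·H2O, AcOH) would then give the all-cis alcohol (1S,4S,5R)-5-TBSO-4-methylcyclohex-2-en-1-ol F9, which is acetylated (Ac2O, pyridine) to 21. The route resumes at 21, and the Mitsunobu step is not needed.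

Step 13. What may go wrong: ionisation of the activated allylic alcohol, leading to SN2′ attack, elimination to a diene or partial retention. Fallback: invert by oxidation and reduction. Starting from 20, Dess–Martin oxidation would give the enone (4S,5R)-5-TBSO-4-methylcyclohex-2-en-1-one F10. Reduction with NaBH4 and CeCl3·7H2O, with hydride attacking anti to the methyl and silyloxy groups, would give the all-cis alcohol F9 (the same compound as in the preceding fallback), and acetylation (Ac2O, pyridine, 4-(dimethylamino)pyridine) leads back to 21.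

Step 21. What may go wrong: poor conversion of the hindered α-branched aldehyde, reaction through the γ-carbon of the phosphonate anion, or formation of (Z) isomers at either alkene. Fallback: extend the chain two carbons at a time. Starting from 33, a Wittig reaction with (triphenyl-λ5-phosphanylidene)acetaldehyde (PhMe, 80 °C) would give the enal (2E)-3-[(1S,2S,4aS,7R,8S,8aR)-2-[(2E)-but-2-en-2-yl]-7-TBSO-3,8-dimethyl-1,2,4a,5,6,7,8,8a-octahydronaphthalen-1-yl]prop-2-enal F11. A Horner–Wadsworth–Emmons reaction with triethyl phosphonoacetate and NaH (THF, 0 °C) would then give 35, where the route resumes.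

## Further compounds

F0 | step 17 | none | none
F1 | step 16 | methyl (2R,3S,4E)-2-[(1S,5R,6S)-5-TBSO-6-methylcyclohex-2-en-1-yl]-3-[(1Z)-1-iodoprop-1-en-2-yl]-4-methylhex-4-enoate (C1 epimer of 29) | C/C=C(\C)[C@@H](/C(C)=C\I)[C@H](C(=O)OC)[C@H]1C=CC[C@@H](O[Si](C)(C)C(C)(C)C)[C@H]1C
F2 | step 16 | methyl (1R,2S,4aS,7R,8S,8aS)-2-[(2E)-but-2-en-2-yl]-7-TBSO-3,8-dimethyl-1,2,4a,7,8,8a-hexahydronaphthalene-1-carboxylate (C1 epimer of 30) | C/C=C(\C)[C@H]1C(C)=C[C@H]2C=C[C@@H](O[Si](C)(C)C(C)(C)C)[C@@H](C)[C@H]2[C@H]1C(=O)OC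
F3 | step 16 | methyl (1R,2S,4aS,7R,8S,8aS)-2-[(2E)-but-2-en-2-yl]-7-TBSO-3,8-dimethyl-1,2,4a,5,6,7,8,8a-octahydronaphthalene-1-carboxylate (C1 epimer of 31) | C/C=C(\C)[C@H]1C(C)=C[C@H]2CC[C@@H](O[Si](C)(C)C(C)(C)C)[C@@H](C)[C@H]2[C@H]1C(=O)OC
F4 | step 16 | [(1R,2S,4aS,7R,8S,8aR)-2-[(2E)-but-2-en-2-yl]-7-TBSO-3,8-dimethyl-1,2,4a,5,6,7,8,8a-octahydronaphthalen-1-yl]methanol (C1 epimer of 32) | C/C=C(\C)[C@H]1C(C)=C[C@H]2CC[C@@H](O[Si](C)(C)C(C)(C)C)[C@@H](C)[C@H]2[C@H]1CO
F5 | step 16 | (1R,2S,4aS,7R,8S,8aS)-2-[(2E)-but-2-en-2-yl]-7-TBSO-3,8-dimethyl-1,2,4a,5,6,7,8,8a-octahydronaphthalene-1-carbaldehyde (C1 epimer of 33) | C/C=C(\C)[C@H]1C(C)=C[C@H]2CC[C@@H](O[Si](C)(C)C(C)(C)C)[C@@H](C)[C@H]2[C@H]1C=O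
F6 | step 11 | (1S,5R,6S)-5-TBSO-6-methylcyclohex-2-en-1-ol | C[C@H]1[C@@H](O)C=CC[C@H]1O[Si](C)(C)C(C)(C)C
F7 | step 11 | (1R,2R,3S,4R,6S)-4-TBSO-3-methyl-7-oxabicyclo[4.1.0]heptan-2-ol | C[C@H]1[C@@H](O)[C@H]2O[C@H]2C[C@H]1O[Si](C)(C)C(C)(C)C
F8 | step 11 | (1S,3R,4R,6S)-4-TBSO-3-methyl-7-oxabicyclo[4.1.0]heptan-2-one | C[C@H]1C(=O)[C@H]2O[C@H]2C[C@H]1O[Si](C)(C)C(C)(C)C
F9 | step 11 | (1S,4S,5R)-5-TBSO-4-methylcyclohex-2-en-1-ol | O[C@@H]1C=C[C@H](C)[C@H](O[Si](C)(C)C(C)(C)C)C1
F10 | step 13 | (4S,5R)-5-TBSO-4-methylcyclohex-2-en-1-one | O=C1C=C[C@H](C)[C@H](O[Si](C)(C)C(C)(C)C)C1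
F11 | step 21 | (2E)-3-[(1S,2S,4aS,7R,8S,8aR)-2-[(2E)-but-2-en-2-yl]-7-TBSO-3,8-dimethyl-1,2,4a,5,6,7,8,8a-octahydronaphthalen-1-yl]prop-2-enal | C/C=C(\C)[C@H]1C(C)=C[C@H]2CC[C@@H](O[Si](C)(C)C(C)(C)C)[C@@H](C)[C@H]2[C@@H]1/C=C/C=O
A1 | alternative 1 | 7-[(2E)-but-2-en-2-yl]-8-(TBSO-methyl)-2-ethenyl-1,3-dimethylbicyclo[2.2.2]oct-5-en-2-ol, ethenyl group syn to the C5=C6 bridge | C/C=C(\C)[C@@H]1[C@@H](CO[Si](C)(C)C(C)(C)C)[C@H]2C=C[C@]1(C)[C@](O)(C=C)[C@H]2C
A2 | alternative 1 | cis-fused decalin with C7 ketone, C3=C4 alkene, C8 methyl and TBSO-methyl group at C1 (decalin numbering) | C/C=C(\C)[C@H]1C(C)=C[C@H]2CCC(=O)[C@@H](C)[C@H]2[C@@H]1CO[Si](C)(C)C(C)(C)C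
A3 | alternative 2 | (3S,4Z)-3-[(2E)-but-2-en-2-yl]-4-methyl-5-[(1R)-3-methyl-4-oxocyclohex-2-en-1-yl]pent-4-enal | C/C=C(\C)[C@H](CC=O)/C(C)=C\[C@H]1CCC(=O)C(C)=C1
A4 | alternative 2 | cis-fused decalin with C7 ketone, C3=C4 alkene, C8 methyl and formyl group at C1 (decalin numbering) | C/C=C(\C)[C@H]1C(C)=C[C@H]2CCC(=O)[C@@H](C)[C@H]2[C@@H]1C=O
A5 | alternative 3 | 5-[(2E)-but-2-en-2-yl]-4-(TBSO-methyl)-6-methylcyclohex-2-en-1-one, the ring-A enone with C1, C2 and C3 stereocentres as in the SMILES | C/C=C(\C)[C@H]1[C@H](C)C(=O)C=C[C@@H]1CO[Si](C)(C)C(C)(C)C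
A6 | alternative 3 | (3Z)-3-(trimethylsilyloxy)penta-1,3-diene | C/C=C(\O[Si](C)(C)C)C=C
A7 | alternative 3 | cis-fused adduct with C4 ketone, C6=C7 trimethylsilyl enol ether, C3 and C8 methyls and TBSO-methyl group at C1 (decalin numbering) | C/C=C(\C)[C@H]1[C@H](C)C(=O)[C@H]2CC=C(O[Si](C)(C)C)[C@@H](C)[C@H]2[C@@H]1CO[Si](C)(C)C(C)(C)C
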